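**Overview**

1. Cuts, in order: the two O-benzyl bonds of a protected precursor. Then, in each inner ring, the bond between the aroyl-bearing carbon C1 and the C2(OH) carbon next to the bridge carbon. Then the two CH2–C(=O)Ar bonds, and last the two pyrone C3–CH2 bonds of the bridge.
2. Enabling feature: round each inner ring the atoms read C1(COAr), C2(OH), C3(CH2 bridge), C4(OMe), C5(H), C6(OH). These map atom for atom onto the side-chain CH2, lactone C2, C3, C4, C5 and C6(–O1) of a 3-alkyl-6-(aroylmethyl)-4-methoxy-2-pyrone, which is an isomer of that ring.
3. Forward order: two triacetic acid lactone rings are tied at C3 by formaldehyde and O-methylated. Both C6 methyl groups are acylated with an aroyl chloride made from methyl orsellinate, so the outer rings are bought. Both inner benzene rings form last, in one operation, each at the expense of a pyrone ring, and hydrogenolysis ends the route.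
4. Stereochemistry: the target has no stereocentre and no stereogenic double bond. The only geometric need is that the ester sits cis to the diketone chain on the transient tetrasubstituted enol ether (E by the sequence rules). That relation is inherited from the pyrone ring.

Key step: step 8

Remark: the transient species 11 and 13 are drawn in one limiting form (O-lithium dienolate; neutral keto tautomer). In the flask they are aggregated or magnesium-chelated enolates, and the two halves of 12 need not open and close at the same moment.

Step 1
Reactants: 1 triacetic acid lactone (4-hydroxy-6-methyl-2H-pyran-2-one, two equivalents); 2 formaldehyde (37% aqueous solution)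
Product: 4 bis(4-hydroxy-6-methyl-2-oxo-2H-pyran-3-yl)methane, via methylidenepyrandione 3 (not isolated)
Conditions: aq. HCHO (0.5 equiv), EtOH/H2O, 70 °C
Reagents that add atoms: none
Why: Knoevenagel condensation at the nucleophilic C3 of 1 gives the electrophilic methylidene dione 3, which a second molecule of 1 intercepts at once in a Michael addition (the tandem process that converts 4-hydroxycoumarin into dicoumarol), and the sparingly soluble product should crystallise from the medium.

Step 2
Reactants: 4 bis(4-hydroxy-6-methyl-2-oxo-2H-pyran-3-yl)methane
Product: 5 bis(4-methoxy-6-methyl-2-oxo-2H-pyran-3-yl)methane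
Conditions: Me2SO4 (2.5 equiv), K2CO3, acetone, reflux
Reagents that add atoms: dimethyl sulfate, COS(=O)(=O)OC
Why: Williamson-type O-alkylation of the vinylogous carboxylate with the hard electrophile dimethyl sulfate should favour the 4-methoxy-2-pyrone over the 2-methoxy-4-pyrone form, as it does for the parent lactone, and any isomeric ether can be removed by chromatography or crystallisation.

Step 3
Reactants: 6 methyl orsellinate (methyl 2,4-dihydroxy-6-methylbenzoate)
Product: 7 methyl 4-benzyloxy-2-hydroxy-6-methylbenzoate
Conditions: BnBr (1.05 equiv), K2CO3, acetone, reflux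
Reagents that add atoms: benzyl bromide, BrCc1ccccc1
Why: In this Williamson ether synthesis the 2-OH is hydrogen-bonded to the ester carbonyl and reacts far more slowly than the free 4-OH, so one equivalent of benzyl bromide should mark only the 4-position with a group that tolerates amide bases and methoxide and leaves under neutral conditions.

Step 4
Reactants: 7 methyl 4-benzyloxy-2-hydroxy-6-methylbenzoate
Product: 8 methyl 4-benzyloxy-2-methoxy-6-methylbenzoate
Conditions: MeI (excess), K2CO3, DMF, 50 °C
Reagents that add atoms: methyl iodide, CI
Why: Williamson methylation in a dipolar aprotic solvent with excess methyl iodide overcomes the chelation of the remaining phenol, which is the only acidic site left.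

Step 5
Reactants: 8 methyl 4-benzyloxy-2-methoxy-6-methylbenzoate
Product: 9 protected orsellinic acid (4-benzyloxy-2-methoxy-6-methylbenzoic acid)
Conditions: KOH (excess), aq. DMSO, 100 °C; then 1 M HCl, 0 °C
Reagents that add atoms: potassium hydroxide (source of the new carboxyl oxygen), [K+].[OH-]
Why: Saponification of a di-ortho-substituted benzoate is slow but proceeds with poorly solvated hydroxide at high temperature, both aryl ethers are inert to base, and cold acidification limits decarboxylation of the electron-rich acid.

Step 6
Reactants: 9 protected orsellinic acid (4-benzyloxy-2-methoxy-6-methylbenzoic acid)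
Product: 10 aroyl chloride (4-benzyloxy-2-methoxy-6-methylbenzoyl chloride)
Conditions: (COCl)2, cat. DMF, CH2Cl2, 0 °C to rt; volatiles removed, used crude
Reagents that add atoms: oxalyl chloride, O=C(Cl)C(=O)Cl
Why: DMF-catalysed acid chloride formation with oxalyl chloride runs under mild, nearly neutral conditions that leave benzyl and methyl aryl ethers untouched and gives only gaseous by-products.

Step 7
Reactants: 5 bis(4-methoxy-6-methyl-2-oxo-2H-pyran-3-yl)methane; 10 aroyl chloride (4-benzyloxy-2-methoxy-6-methylbenzoyl chloride, 2.2 equiv)
Product: 12 bis{6-[2-(4-benzyloxy-2-methoxy-6-methylphenyl)-2-oxoethyl]-4-methoxy-2-oxo-2H-pyran-3-yl}methane, via dilithium bis-dienolate 11 (not isolated)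
Conditions: LiN(SiMe3)2 (4.4 equiv), THF, −78 °C; then 10 in THF, −78 to −20 °C; 1 M HCl quench, 0 °C
Reagents that add atoms: lithium bis(trimethylsilyl)amide, [Li+].C[Si](C)(C)[N-][Si](C)(C)C (its lithium appears in 11 only; none of its atoms remain in 12)
Why: Lateral deprotonation of both C6 methyl groups gives the extended dienolate 11 (ring lithiation at C3 is excluded because that carbon carries the bridge), and C-acylation at the exocyclic carbon, a vinylogous Claisen-type acylation known for 6-methyl-4-methoxy-2-pyrones and for the related dioxinone dienolates, is carried through by the two further equivalents of base, which take up the more acidic CH2 protons of the product.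

Step 8
Reactants: 12 bis{6-[2-(4-benzyloxy-2-methoxy-6-methylphenyl)-2-oxoethyl]-4-methoxy-2-oxo-2H-pyran-3-yl}methane
Product: 14 digriseophene A bis(benzyl ether), bis[3-(4-benzyloxy-2-methoxy-6-methylbenzoyl)-2,4-dihydroxy-6-methoxyphenyl]methane, via ring-opened bis(enol ether ester) 13 (not isolated)
Conditions: Mg(OMe)2 (10 equiv), MeOH/THF, reflux, Ar; then 1 M HCl, 0 °C
Reagents that add atoms: magnesium methoxide, C[O-].C[O-].[Mg+2] (its methoxide is built into 13 only and is expelled again on ring closure; 14 is an isomer of 12)
Why: Methoxide adds to each lactone carbonyl (pyrone C2) and the ring opens reversibly to the (E)-3-methoxy-5,7-dioxohept-2-enoate 13, whose 1,3-diketone is held as a magnesium chelate and whose ester stays cis to the diketone chain because both were members of the pyrone ring. The chelated central carbon of the diketone (the former side-chain CH2) then attacks the ester carbonyl, methoxide leaves, and tautomerisation to the benzene ring makes the sequence irreversible, the former lactone carbon and the former C6 ending as the two C–OH carbons beside the aroyl group. The closest known reaction type is the base-induced isomerisation of 6-(2-oxoalkyl)- and 6-phenacyl-4-methoxy-2-pyrones to 2,6-dihydroxy-4-methoxyphenyl ketones, that is the intramolecular Claisen (Dieckmann-type) folding of a 3,5,7-triketo ester, used here twice in one molecule. Each of the two new six-membered carbocycles closes in the 6-exo-trig mode at the ester carbonyl, and no stereocentre is created. The step needs C-acylation rather than aldol closure, retro-Claisen scission or mere return to the pyrone: the ester alpha carbon is a fully substituted enol-ether carbon and cannot act as a nucleophile, the aryl ketone is screened by its ortho OMe and CH3 groups against both enolate and methoxide, and magnesium chelation keeps the C5 carbonyl enolised and hence unreactive towards methoxide. Methoxide in methanol also makes any addition-elimination at C4 degenerate, so the position of the 4-OMe group is never at risk.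

Step 9
Reactants: 14 digriseophene A bis(benzyl ether)
Product: 15 digriseophene A, bis[2,4-dihydroxy-3-(4-hydroxy-2-methoxy-6-methylbenzoyl)-6-methoxyphenyl]methane
Conditions: H2 (1 atm), 10% Pd/C, EtOAc, rt; stopped after uptake of 2 equiv H2
Reagents that add atoms: none
Why: Heterogeneous catalytic hydrogenolysis of aryl benzyl ethers is fast at ambient pressure, whereas the tetra-ortho-substituted, hydrogen-bonded diaryl ketones and the diarylmethane bridge should be inert under these neutral conditions, which also spare the acid- and air-sensitive bis-phloroglucinol core.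

**Compound list**

1 | triacetic acid lactone (4-hydroxy-6-methyl-2H-pyran-2-one) | Cc1cc(O)cc(=O)o1 | starting material
2 | formaldehyde | C=O | starting material
3 | 6-methyl-3-methylidene-2H-pyran-2,4(3H)-dione (not isolated) | C=C1C(=O)C=C(C)OC1=O | intermediate
4 | bis(4-hydroxy-6-methyl-2-oxo-2H-pyran-3-yl)methane | Cc1cc(O)c(Cc2c(O)cc(C)oc2=O)c(=O)o1 | intermediate
5 | bis(4-methoxy-6-methyl-2-oxo-2H-pyran-3-yl)methane | Cc1cc(OC)c(Cc2c(OC)cc(C)oc2=O)c(=O)o1 | intermediate
6 | methyl orsellinate (methyl 2,4-dihydroxy-6-methylbenzoate) | COC(=O)c1c(C)cc(O)cc1O | starting material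
7 | methyl 4-benzyloxy-2-hydroxy-6-methylbenzoate | COC(=O)c1c(C)cc(OCc2ccccc2)cc1O | intermediate
8 | methyl 4-benzyloxy-2-methoxy-6-methylbenzoate | COC(=O)c1c(C)cc(OCc2ccccc2)cc1OC | intermediate
9 | 4-benzyloxy-2-methoxy-6-methylbenzoic acid | COc1cc(OCc2ccccc2)cc(C)c1C(=O)O | intermediate
10 | 4-benzyloxy-2-methoxy-6-methylbenzoyl chloride | COc1cc(OCc2ccccc2)cc(C)c1C(=O)Cl | intermediate
11 | dilithium bis-dienolate of 5, deprotonated at both C6 methyl groups (not isolated) | [Li+].[Li+].C=C1C=C(OC)C(CC2=C([O-])OC(=C)C=C2OC)=C([O-])O1 | intermediate
12 | bis{6-[2-(4-benzyloxy-2-methoxy-6-methylphenyl)-2-oxoethyl]-4-methoxy-2-oxo-2H-pyran-3-yl}methane | COc1cc(OCc2ccccc2)cc(C)c1C(=O)Cc1cc(OC)c(Cc2c(OC)cc(CC(=O)c3c(C)cc(OCc4ccccc4)cc3OC)oc2=O)c(=O)o1 | intermediate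
13 | dimethyl 2,2'-methylenebis[(2E)-7-(4-benzyloxy-2-methoxy-6-methylphenyl)-3-methoxy-5,7-dioxohept-2-enoate] (not isolated) | COC(=O)/C(C/C(C(=O)OC)=C(OC)/CC(=O)CC(=O)c1c(C)cc(OCc2ccccc2)cc1OC)=C(OC)\CC(=O)CC(=O)c1c(C)cc(OCc2ccccc2)cc1OC | intermediate
14 | digriseophene A bis(benzyl ether), bis[3-(4-benzyloxy-2-methoxy-6-methylbenzoyl)-2,4-dihydroxy-6-methoxyphenyl]methane | COc1cc(O)c(C(=O)c2c(C)cc(OCc3ccccc3)cc2OC)c(O)c1Cc1c(OC)cc(O)c(C(=O)c2c(C)cc(OCc3ccccc3)cc2OC)c1O | intermediate
15 | digriseophene A (achiral) | COc1cc(O)c(C(=O)c2c(C)cc(O)cc2OC)c(O)c1Cc1c(OC)cc(O)c(C(=O)c2c(C)cc(O)cc2OC)c1O | target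

**Step count**

Total step count: 9.
Longest linear sequence: 7 steps (6 → 7 → 8 → 9 → 10 → 12 → 14 → 15). The pyrone arm (1 → 4 → 5) joins at step 7.

**Steps most likely to fail**

1. Step 8, the twofold recyclisation.
   - What may go wrong: the lactone carbonyl is crowded by the bridge, and the aroylmethyl pyrone is deactivated once it is enolised, so ring opening may stall. Only one half may close. Retro-Claisen scission of the diketone may outrun closure. The opened chain may re-lactonise on acidification.
   - Fallback (sets out from 1 and 10, comes back at 14): the inner rings are made before the bridge. Lactone 1 is O-methylated (Me2SO4, K2CO3, acetone) to 4-methoxy-6-methyl-2H-pyran-2-one F1. Its C6-methyl dienolate (LiN(SiMe3)2, THF, −78 °C) is acylated with 10 to 6-[2-(4-benzyloxy-2-methoxy-6-methylphenyl)-2-oxoethyl]-4-methoxy-2H-pyran-2-one F2. This single, unhindered pyrone is isomerised with Mg(OMe)2 in methanol to the monomeric benzophenone (4-benzyloxy-2-methoxy-6-methylphenyl)(2,6-dihydroxy-4-methoxyphenyl)methanone F3. Two molecules of F3 are then joined at one of their two equivalent free ring positions with half an equivalent of formaldehyde 2 (aqueous KOH/MeOH). This is a Lederer–Manasse hydroxymethylation followed by capture of the quinone methide, the usual way to methylene-bridged acylphloroglucinols, and it gives 14.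

2. Step 7, the double acylation.
   - What may go wrong: the dienolate may be acylated on oxygen. Proton transfer from the more acidic mono-acylated product may quench the second dienolate. The excess amide base may consume the hindered acid chloride.
   - Fallback (sets out from 8 and 5, comes back at 12): the carbonyl carbon is brought in at the aldehyde level and oxidised afterwards. Ester 8 is reduced with LiAlH4 (THF, 0 °C) to [4-(benzyloxy)-2-methoxy-6-methylphenyl]methanol F4. This is oxidised with MnO2 (CH2Cl2) to 4-benzyloxy-2-methoxy-6-methylbenzaldehyde F5. Dienolate 11, now made from 5 with only two equivalents of base, adds to two equivalents of F5 at −78 °C in an aldol-type addition, the standard reaction of lithiated 4-methoxy-6-methyl-2-pyrones. The product is the bis-carbinol bis{6-[2-(4-benzyloxy-2-methoxy-6-methylphenyl)-2-hydroxyethyl]-4-methoxy-2-oxo-2H-pyran-3-yl}methane F6, a mixture of diastereomers of no consequence. Dess–Martin periodinane (CH2Cl2, rt) oxidises both carbinols to 12.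

3. Step 2, the twofold O-methylation.
   - What may go wrong: alkylation may occur at the lactone carbonyl oxygen instead of the 4-oxygen, or at C3. The second methylation may stay incomplete because of the strong internal hydrogen bonds. The base may induce retro-Michael loss of the bridge.
   - Fallback (sets out from 4, comes back at 5): the C4–O bond is made instead of the O–CH3 bond. Compound 4 is sulfonylated (TsCl, Et3N, CH2Cl2, 0 °C), which for 4-hydroxy-2-pyrones occurs on the 4-oxygen, to give bis[6-methyl-2-oxo-4-(tosyloxy)-2H-pyran-3-yl]methane F7. Methoxide (NaOMe, MeOH/THF, 0 °C) then displaces both sulfonates by conjugate addition-elimination at C4. The methoxy groups can therefore only end up at C4 of a 2-pyrone, giving 5.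

**Further compounds**

F1 | step 8 | 4-methoxy-6-methyl-2H-pyran-2-one | COc1cc(C)oc(=O)c1
F2 | step 8 | 6-[2-(4-benzyloxy-2-methoxy-6-methylphenyl)-2-oxoethyl]-4-methoxy-2H-pyran-2-one | COc1cc(OCc2ccccc2)cc(C)c1C(=O)Cc1cc(OC)cc(=O)o1
F3 | step 8 | (4-benzyloxy-2-methoxy-6-methylphenyl)(2,6-dihydroxy-4-methoxyphenyl)methanone | COc1cc(O)c(C(=O)c2c(C)cc(OCc3ccccc3)cc2OC)c(O)c1
F4 | step 7 | [4-(benzyloxy)-2-methoxy-6-methylphenyl]methanol | COc1cc(OCc2ccccc2)cc(C)c1CO
F5 | step 7 | 4-benzyloxy-2-methoxy-6-methylbenzaldehyde | COc1cc(OCc2ccccc2)cc(C)c1C=O
F6 | step 7 | bis{6-[2-(4-benzyloxy-2-methoxy-6-methylphenyl)-2-hydroxyethyl]-4-methoxy-2-oxo-2H-pyran-3-yl}methane (mixture of diastereomers, both carbinol centres uncontrolled and removed on oxidation) | COc1cc(OCc2ccccc2)cc(C)c1C(O)Cc1cc(OC)c(Cc2c(OC)cc(CC(O)c3c(C)cc(OCc4ccccc4)cc3OC)oc2=O)c(=O)o1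
F7 | step 2 | bis[6-methyl-2-oxo-4-(tosyloxy)-2H-pyran-3-yl]methane | Cc1cc(OS(=O)(=O)c2ccc(C)cc2)c(Cc2c(OS(=O)(=O)c3ccc(C)cc3)cc(C)oc2=O)c(=O)o1
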